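None of this flask's constants is given, so you read what you need from the three earlier runs. The question is how much product forms and whether its excess holds.

common to all: impurity 1.5 mM
- spring: left-handed substrate 0.80 M; right-handed substrate 0.80 M; reagent 2 M; free catalyst 4 mM; racemization catalyst 8 mM; run made earlier
- winter: left-handed substrate 0.80 M; right-handed substrate 0.80 M; reagent 2 M; free catalyst 16 mM; racemization catalyst 8 mM; run made earlier
- midnight: left-handed substrate 0.40 M; right-handed substrate 0.40 M; reagent 2 M; free catalyst 8 mM; racemization catalyst 8 mM; run made earlier
- flask: left-handed substrate 0.80 M; right-handed substrate 0.80 M; reagent 2.00 M; free catalyst 8.0 mM; racemization catalyst 8.0 mM; time 8.0 d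

| run | time / d | left-handed product / % | right-handed product / % |
|---|---|---|---|
| spring | 1.25 | 3.2 | 1.9 |
| spring | 2.50 | 4.9 | 2.7 |
| spring | 3.00 | 5.9 | 3.2 |
| spring | 5.00 | 10.0 | 4.7 |
| spring | 6.00 | 11.7 | 6.0 |
| spring | 8.00 | 15.2 | 7.8 |
| winter | 1.25 | 7.5 | 4.0 |
| winter | 2.50 | 14.4 | 7.1 |
| winter | 3.00 | 16.2 | 8.5 |
| winter | 5.00 | 23.6 | 12.4 |
| winter | 6.00 | 26.9 | 13.7 |
| winter | 8.00 | 32.2 | 15.9 |
| midnight | 0.625 | 3.3 | 1.8 |
| midnight | 1.25 | 5.0 | 2.4 |
| midnight | 2.50 | 9.6 | 4.7 |
| midnight | 4.00 | 14.7 | 7.3 |
| midnight | 8.00 | 25.5 | 12.7 |

(scatter of a reading: 0.3 percentage points)

- free catalyst is single-handed; left-handed substrate and right-handed substrate are mirror images of each other, charged as a racemate, each of them at the stated concentration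
- steps under discussion: free catalyst + impurity -> spent catalyst; reagent + free catalyst + left-handed substrate -> free catalyst + left-handed product; reagent -> decomposition product; left-handed substrate + racemization catalyst <-> right-handed substrate + racemization catalyst; reagent + free catalyst + right-handed substrate -> free catalyst + right-handed product; 2 free catalyst <-> resting dimer
- an excess is below zero if the other one leads

* left-handed product and right-handed product together, in percent of the left-handed substrate and right-handed substrate charged together, at 8.0 d
* excess of left-handed product over right-handed product in the product at 8.0 d
* whether the exchange between left-handed substrate and right-handed substrate keeps pace with the reaction: how far the product's excess at 8.0 d gets from its value without exchange to its value with instant exchange (above 80% keeps pace, below 20% hardly takes part, else lags behind)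

Take the free catalyst first. By hand, more of it speeds both hands alike, so the yield should rise. From spring to winter its charge grows 4.00 times, yet the yield at 8.00 d goes from 23.0% to 48.1%, about twice.

The excess is the harder test. The free catalyst takes left-handed substrate faster, so a fast run should drain that hand unless the exchange refills it. Winter has the largest yield, and it gives a selectivity factor of 2.03 as a reading. From that factor, take the held excess, the product's excess while exchange keeps the two substrates equal, (s−1)/(s+1): 33.9%. Spring reads 32.2%. Midnight, with half the substrate, reads 33.5%.

Now time. Without exchange, winter's final readings would leave 35.6% of the left-handed charge and 68.2% of the right-handed charge, so late gains should come nearly level. Instead, from 3.00 d to 8.00 d, the gain in left-handed product over the gain in right-handed product reads 2.16.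

This flask has less catalyst than winter, so I commit to the held excess, 33.9%. The forecast gives 35%, 33% and keeps pace, its excess lying 0.90 percentage points below mine: “Without exchange, winter's ratio would fall to about 1.6 at its conversion; it stays at 2.0.”

The simulation gives 35.7%, 33.5% and keeps pace, 96% of the way.

    free catalyst + impurity → spent catalyst (k = 4590 M⁻¹ h⁻¹)
    reagent + free catalyst + left-handed substrate → free catalyst + left-handed product (k = 0.703 M⁻² h⁻¹)
    reagent → decomposition product (k = 2.79 × 10⁻⁵ h⁻¹)
    left-handed substrate + racemization catalyst ⇌ right-handed substrate + racemization catalyst, rate k4*[racemization catalyst]*[left-handed substrate] forward; the back reaction follows from the equilibrium constant (k = 16.2 M⁻¹ h⁻¹)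
    reagent + free catalyst + right-handed substrate → free catalyst + right-handed product (k = 0.348 M⁻² h⁻¹)
    2 free catalyst ⇌ resting dimer, settled at all times (K = 283 M⁻¹)

This flask ends 0.40 points below the held excess. With the conversion of left-handed substrate into right-handed substrate, both ways, taken away, this flask's excess falls from 33.5% to 27.5% and the pace answer turns. The reacted part of this flask, 35.7%, has two causes acting together: without the association of free catalyst to resting dimer, both ways, it is 59.8%, against the forecast's 35%, and the time allowed, set tenfold, gives 89.8%. The forward half-life of the exchange alone, 0.22 d, lies far below the 19 d half-life of right-handed substrate by its reaction at 3.23 d. A neighbour flask charged with 0.032 M of free catalyst reaches a yield of 59.9%, and its excess stands at 33.2%.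

The earlier runs and the new flask stem from a simulated flask with made-up constants; the scatter is artificial.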